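In the closed, stirred vessel E starts as a solid with none of it in solution, and you need to know whether Friday's warming meets anything still unreacted.

| flask | E | temperature | remark | time |
|---|---|---|---|---|
| elm | 1.9 M | −25 °C | run made earlier |  |
| larch | 1.9 M | −10 °C | run made earlier |  |
| Saturday's | 2.9 M |  | at −20 °C throughout | 5.0 h |
| Friday's | 2.9 M |  | at −20 °C until 1.5 h, from then on at 0 °C | 8.0 h |

- elm (time / h: Z / %, E / %): 0.500: 52.3, 4.1; 1.33: 85.7, 0; 2.50: 86.8, 0.3; 4.00: 86.5, 0; 6.00: 86.4, 0; 8.00: 86.2, 0.2; 10.0: 86.8, 0.1
- larch (time / h: Z / %, E / %): 0.333: 64.7, 20.7; 0.833: 86.6, 0; 1.50: 86.8, 0.2; 2.50: 86.6, 0; 4.00: 87.0, 0.2; 5.00: 86.9, 0.3; 6.00: 87.1, 0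

(readings scatter by 0.3 percentage points)

- given per volume of solution although it is solid: E
- at the start none of E is in solution
- in a conversion G counts as not yet reacted
- what has only dissolved of E counts as not reacted

- which of the two ends with the higher amount of Z, in percent of the E charged ("neither" if they lie within 2 percentage points) (Saturday's / Friday's / neither)
- Z at the end, in percent of the E charged, Saturday's
- Z at the end, in percent of the E charged, Friday's

My own reckoning starts from the elm run. E reads 4.1 % at 0.500 h, so a charge of 1.9 M goes at a mean rate r = 3.64 M h⁻¹. The warmer larch run gives 4.52 M h⁻¹, faster, so I take r as a cautious figure for −20 °C and assume that it holds at 2.9 M. Z's distance from the elm plateau reading of 86.8 % shrinks from its first to its second elm reading at a read half-life τ = 0.167 h.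

Now fold the givens together as n = (t_w − c/r)/τ, with c the charge and t_w the time of the change. For Friday's this gives 4.22, the count of half-lives that fit between the solid's reckoned disappearance and the warming. The elm gap of 34 percentage points would shrink over n half-lives to 1.9 points, below the margin of 2 points, so I say neither.

But n tells when the flask finishes, not at what level. The plateaus at −25 °C and −10 °C agree, yet both runs were charged at 1.9 M, and 2.9 M is unread. I still put both flasks at 86.8 %.

The forecast also says neither, but lower, with 86 % for Saturday's and 85.5 % for Friday's: “Friday's warming comes after most conversion, so both should reach about the same yield.”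

Saturday's ends at 84.9 % and Friday's at 84.9 %, so the answer is neither.

    J ⇌ G (K = 5.50, k = 0.0150 min⁻¹, Ea = 83.0 kJ mol⁻¹, ΔH = −47.0 kJ mol⁻¹)
    G ⇌ X (K = 2.00, k = 0.150 min⁻¹, Ea = 70.0 kJ mol⁻¹, ΔH = −52.0 kJ mol⁻¹)
    J → Z (k = 0.140 min⁻¹, Ea = 77.0 kJ mol⁻¹)
    E ⇌ J, rate k4*(cs4 - [J]) while solid is left; crystals form when [J] > cs4 (solubility = 2.20 M, k = 0.0360 min⁻¹)
    G → D (k = 0.320 min⁻¹, Ea = 81.0 kJ mol⁻¹)
    J + Z → Q (k = 0.00370 M⁻¹ min⁻¹, Ea = 58.0 kJ mol⁻¹)
    (constants at −20 °C)

In Friday's, half of the dissolving of E is done by 0.356 h, earlier than the change at 1.5 h. At that change, E, J, G and X together hold 0.234 % of the charge, with n at 4.22. A neighbour of Friday's charged with 0.72 M has n = 7.80, and at 8.00 h it has 0 % of its E left, solid or dissolved, and 88.9 % of Z.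

Readings and results were computed with made-up constants; scatter was added.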